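## Analysis of the target

Target 14 is an isoflavone. Ring A (C4a–C8a, methoxyl at C7) is fused to the pyranone ring C (O1, C2, C3, C4). C3 carries ring B (C1'–C6'), which has a methoxyl at C2' and a 2,2-dimethylpyran (ring D: O1'', C2'', C3''=C4'') fused across C3'–C4'.

The molecule has no stereocentre. The only one met on the way is C3 of the dihydro precursor 13, which is racemic and becomes trigonal in the last step.

The most sensitive group is the C3''=C4'' double bond of ring D. It is a styrene flanked by two ortho oxygens, so protonation gives a doubly stabilised benzylic cation. Strong acids, electrophilic halogen and hydrogenation are therefore excluded. The chromone is a vinylogous ester open to nucleophiles at C2 and is best unveiled last.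

The difficulties are regiochemical. Ring B needs the contiguous 2'-O, 3'-C, 4'-O pattern with ring D fused on the correct side. The C3–C1' bond is hindered by the C2' methoxyl. Ring C must close onto ring A so that the methoxyl ends at C7 and not at C5.

The strategy rests on C4a, which lies ortho to O1 and para to the C7 methoxyl. This is exactly the position of the bromine in the commercial phenol 9. The C4–C4a bond can therefore be made from an aryl anion at C4a and an ester carbon at C4, without acid, and with the regiochemistry fixed by the halogen.

## Retrosynthetic reasoning

**14 ⇒ 13.** The C2=C3 double bond is removed first, which leads back to the isoflavanone 13. With C2–C3 saturated, ring C can be closed from a freely rotating 3-aryloxypropanoate, so no alkene geometry has to be controlled. The forward step is a dehydrogenation that takes one hydrogen each from C2 and C3. Ring D offers no abstractable hydride, because C2'' is quaternary.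

**13 ⇒ 10.** Ring C is cut at C4–C4a, the aryl–carbonyl bond. This splits the molecule into a ring A piece and a ring B arylpropanoate, and it is the one cut of ring C that can be made in the forward sense under purely basic conditions. An acid-mediated acylation of ring A would endanger ring D and could also attack the position between the two oxygens. A cut at C3–C1' would demand a hindered coupling next to the C2' methoxyl. In 10 the bromine marks C4a. The forward reaction must exchange it for lithium faster than the C3 hydrogen is removed; the aryllithium 11 then adds to the ester, and the adduct 12 gives 13.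

**10 ⇒ 8 + 9.** The ether bond O1–C2 is cut in the sense of a conjugate addition. This makes the route convergent: phenol 9 is commercial and already carries bromine and methoxyl in the right places, and acrylate 8 contains all of ring B, ring D, C2, C3 and C4. The forward oxa-Michael addition creates C3 as a racemic centre, which is of no consequence.

**8 ⇒ 7 ⇒ 5.** The ester carbon of 8 (the future C4) is cut from the vinyl carbon. Enol triflate 7 is the precursor, and it comes from methyl ketone 5 through enolate 6. The acetyl group of 5 thus supplies C3 (its carbonyl carbon) and C2 (its methyl carbon), and a carbonylation supplies C4. Two steps replace a longer homologation and α-methylenation of an arylacetic ester.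

**5 ⇒ 4 ⇒ 1 + 2.** After removal of the O-methyl group, ring D is cut at C3'–C4'' and O1''–C2''. This is the retron of a chromenylation of the resorcinol-type ketone 1 with prenal 2 through oxatriene 3. The carbon between the two hydroxyls of 1 is the nucleophile. The hydroxyl ortho to the acetyl group is tied up in a hydrogen bond, so the other oxygen closes the pyran. The chelated hydroxyl of 4 is left to become the C2' methoxyl.

## Alternatives that were turned down

**Alternative 1:** Ring B is not bought as an arene but grown from cyclohexane-1,3-dione A1. Ring D is cut at the same two bonds as above, but with ring B at the cyclohexenone level. In the forward key step A1 condenses through its central carbon with prenal 2, and the 1-oxatriene closes by oxa-6π electrocyclisation to the bicyclic enone A2.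

- **For:** A1 is symmetrical, so the pyran can be fused in only one way. The remaining carbonyl marks C2' and its α-methylene marks C1'.
- **Against:** The α-carbon of A2 must still be joined to C3, either by enolate arylation with a base-sensitive 3-halochromone or by building rings C and A afterwards. Ring B must then be dehydrogenated to the phenol and methylated, in the presence of the electron-rich alkene of ring D. None of these extra operations helps with ring C.
- **Comparison:** On the regiochemistry of the pyran annulation this alternative is stronger, because symmetry is surer than the hydrogen-bond bias used in step 1. The chosen route offers in exchange an aromatic ring B with the correct oxygen pattern after two steps, and it concentrates its risk in one ring closure.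

**Alternative 2:** Ring B is cut at C1'–C2', C2'–C3' and C4'–C5'. This leads back to the dienyl diazoketone A3, which is attached to a finished 7-methoxychromone, and to the prenyl-bearing siloxyalkyne A4. In the forward key step, photochemical Wolff rearrangement of A3 gives a vinylketene. This adds to A4 in a [2+2] sense, the cyclobutenone opens, and six-electron closure with tautomerisation gives phenol A5 (free 2'-hydroxyl, 3'-prenyl, 4'-silyloxy).

- **For:** Every substituent of ring B is placed by the annulation. The plan is convergent, and rings A and C are already at the chromone level, so no late dehydrogenation is needed. On these two points it is stronger than the chosen route.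
- **Against:** The chromone is itself a strong chromophore and a Michael acceptor, so the irradiation competes with its own photochemistry. The ketene intermediates can be intercepted by the prenyl double bond. A3 and A4 each take several steps to make. After A5, three more operations are needed: methylation of the 2'-hydroxyl, desilylation and oxidative closure of ring D.
- **Comparison:** The chosen strategy offers commercial aromatic building blocks, ground-state chemistry only, and roughly half the step count.

**Alternative 3:** Ring C is cut at O1–C2 and C4–C4a. Both bonds are formed between 3-methoxyphenol A6 and the bis(2,4,6-trichlorophenyl) arylmalonate A7. In the forward key step, transesterification gives an aryl ester, thermal loss of the second aryloxide gives an aryloxycarbonyl ketene, and this acylates ring A para to its methoxyl to give the 4-hydroxycoumarin A8.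

- **For:** It makes the same C4–C4a bond as the chosen route and O1–C2 in the same operation. It needs no halogen, no organolithium and no cryogenic step, and A6 is cheaper than 9. On operational simplicity it is stronger.
- **Against:** The condensation needs high temperature, which ring D may not tolerate. The regiochemistry rests only on the electronic preference of A6, and attack between the two oxygens would give the 5-methoxy series. A7 requires an arylacetic ester, its carboxylation and an activation. A8 has C2 at the acid level and C4 as an enol, so the vinylogous acid must be capped, the lactone reduced and water eliminated under acid, which ring D tolerates poorly.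
- **Comparison:** The chosen strategy offers regiochemistry fixed by the C–Br bond, a ring C with the carbonyl already at C4, base-only conditions, and seven steps in all.

Key step: step 6

## Route

Remark on stereochemistry: compounds 10, 11, 12 and 13 are racemic. The SMILES show one enantiomer, (S) at C3 for 10 and 13. The configuration has no consequence, because C3 becomes trigonal in step 7.

Step 1
Reactants: 1 2,4-dihydroxyacetophenone; 2 3-methylbut-2-enal (prenal)
Product: 4 1-(5-hydroxy-2,2-dimethyl-2H-chromen-6-yl)ethanone, via oxatriene 3 (not isolated)
Conditions: pyridine, 140 °C, sealed tube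
Reagents that add atoms: none
Why: Chromenylation of a resorcinol: the ring carbon between the two hydroxyls adds to the aldehyde, loss of water gives the 1-oxatriene 3, and oxa-6π electrocyclisation closes the pyran. The hydroxyl ortho to the acetyl group is held in a hydrogen bond to the carbonyl, so the para oxygen should become the pyran oxygen and the angular 5-hydroxy-6-acetyl chromene should result.

Step 2
Reactants: 4 1-(5-hydroxy-2,2-dimethyl-2H-chromen-6-yl)ethanone
Product: 5 1-(5-methoxy-2,2-dimethyl-2H-chromen-6-yl)ethanone
Conditions: MeI, K2CO3, DMF, 50 °C
Reagents that add atoms: methyl iodide, CI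
Why: Williamson O-methylation of the hydrogen-bonded phenol, which needs a polar aprotic solvent and gentle warming. K2CO3 is too weak to enolise the ketone, so no C-methylation is expected.

Step 3
Reactants: 5 1-(5-methoxy-2,2-dimethyl-2H-chromen-6-yl)ethanone
Product: 7 1-(5-methoxy-2,2-dimethyl-2H-chromen-6-yl)ethenyl trifluoromethanesulfonate, via potassium enolate 6 (not isolated)
Conditions: KN(SiMe3)2, THF, −78 °C; PhNTf2, −78 to 0 °C; sat. aq. NH4Cl
Reagents that add atoms: N-phenylbis(trifluoromethanesulfonimide), O=S(=O)(N(c1ccccc1)S(=O)(=O)C(F)(F)F)C(F)(F)F
Why: Standard enol triflate synthesis: the acetyl methyl group is the only acidic site, and the potassium enolate 6 is sulfonylated on oxygen by the triflimide. The product is an electron-rich α-aryl vinyl triflate and should be purified on base-washed silica and used promptly.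

Step 4
Reactants: 7 1-(5-methoxy-2,2-dimethyl-2H-chromen-6-yl)ethenyl trifluoromethanesulfonate
Product: 8 methyl 2-(5-methoxy-2,2-dimethyl-2H-chromen-6-yl)prop-2-enoate
Conditions: Pd(OAc)2 (cat.), PPh3, CO (1 atm), MeOH, Et3N, DMF, 50 °C
Reagents that add atoms: carbon monoxide, [C-]#[O+]; methanol, CO
Why: Palladium-catalysed methoxycarbonylation of an enol triflate: zerovalent palladium formed in situ inserts into the C–OTf bond, CO inserts, and methanol cleaves the acylpalladium. The cis-disubstituted alkene of ring D and the aryl ethers do not take part, and the carbon introduced here becomes C4.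

Step 5
Reactants: 8 methyl 2-(5-methoxy-2,2-dimethyl-2H-chromen-6-yl)prop-2-enoate; 9 2-bromo-5-methoxyphenol
Product: 10 methyl 3-(2-bromo-5-methoxyphenoxy)-2-(5-methoxy-2,2-dimethyl-2H-chromen-6-yl)propanoate (racemic)
Conditions: Cs2CO3 (0.2 equiv), 9 (1.5 equiv), DMF, rt to 40 °C; AcOH quench
Reagents that add atoms: none
Why: Base-catalysed oxa-Michael addition of a phenoxide to a 2-arylacrylate; the aryl-stabilised ester enolate is protonated by the excess phenol, which regenerates the phenoxide. The new centre (the future C3) is set by unselective protonation and is racemic, which is acceptable because step 7 removes it.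

Step 6
Reactants: 10 methyl 3-(2-bromo-5-methoxyphenoxy)-2-(5-methoxy-2,2-dimethyl-2H-chromen-6-yl)propanoate (racemic)
Product: 13 7-methoxy-3-(5-methoxy-2,2-dimethyl-2H-chromen-6-yl)chroman-4-one (racemic), via aryllithium 11 (not isolated), via lithium hemiketal alkoxide 12 (not isolated)
Conditions: t-BuLi (2.1 equiv), THF/Et2O/pentane, −100 °C, then −78 °C; sat. aq. NH4Cl, −78 °C
Reagents that add atoms: none
Why: Parham cyclisation: t-BuLi attacks the bromine of 10 and gives aryllithium 11, and the second equivalent destroys the t-BuBr formed, so the exchange cannot reverse. The carbanion at C4a adds to the ester carbon in a 6-exo-trig closure, which forms C4–C4a and ring C as the lithium hemiketal alkoxide 12; work-up releases ketone 13 and methanol. The closest known reaction type is halogen–lithium exchange followed by intramolecular acylation of ortho-bromoaryl esters, acids and amides, which gives indanones, tetralones and chroman-4-ones. No stereocentre is created: C3 is already present and racemic, and the hemiketal carbon of 12 is lost on collapse. The step needs the exchange to outrun removal of the C3 hydrogen (acidified by ester and aryl, with an aryloxide in the β-position) and addition of t-BuLi to the ester. At −100 °C, exchange at an aryl bromide activated by the ortho ether oxygen should be much faster than proton transfer from a hindered tertiary C–H or attack of the bulky base on the carbonyl. Once formed, 11 is trapped intramolecularly, and because 12 persists in the cold no ketone is exposed to organolithium. The bromine defines C4a, so only the 7-methoxy isomer can form, and the absence of acid leaves ring D untouched.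

Step 7
Reactants: 13 7-methoxy-3-(5-methoxy-2,2-dimethyl-2H-chromen-6-yl)chroman-4-one (racemic)
Product: 14 7-methoxy-3-(5-methoxy-2,2-dimethyl-2H-chromen-6-yl)-4H-chromen-4-one
Conditions: DDQ (1.5 equiv), 1,4-dioxane, reflux
Reagents that add atoms: none
Why: Quinone dehydrogenation of a chroman-4-one to the chromone, a standard conversion of isoflavanones into isoflavones: hydride is taken from C2 (assisted by O1 and the enol) and a proton is lost from C3. Ring D has no abstractable hydride at its quaternary C2'', and 2,2-dimethylchromenes are themselves typical products of DDQ dehydrogenation, so ring D should survive. The C3 stereocentre disappears.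

## Compound list

1 | 2,4-dihydroxyacetophenone | CC(=O)c1ccc(O)cc1O | starting material
2 | 3-methylbut-2-enal (prenal) | CC(C)=CC=O | starting material
3 | 4-acetyl-3-hydroxy-2-(3-methylbut-2-enylidene)cyclohexa-3,5-dien-1-one (1-oxatriene; dienyl chain cis to the ring carbonyl) | CC(=O)C1=C(O)/C(=C/C=C(C)C)C(=O)C=C1 | intermediate (not isolated)
4 | 1-(5-hydroxy-2,2-dimethyl-2H-chromen-6-yl)ethanone | CC(=O)c1ccc2OC(C)(C)C=Cc2c1O | intermediate
5 | 1-(5-methoxy-2,2-dimethyl-2H-chromen-6-yl)ethanone | CC(=O)c1ccc2OC(C)(C)C=Cc2c1OC | intermediate
6 | potassium 1-(5-methoxy-2,2-dimethyl-2H-chromen-6-yl)ethenolate | [K+].[O-]C(=C)c1ccc2OC(C)(C)C=Cc2c1OC | intermediate (not isolated)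
7 | 1-(5-methoxy-2,2-dimethyl-2H-chromen-6-yl)ethenyl trifluoromethanesulfonate | C=C(OS(=O)(=O)C(F)(F)F)c1ccc2OC(C)(C)C=Cc2c1OC | intermediate
8 | methyl 2-(5-methoxy-2,2-dimethyl-2H-chromen-6-yl)prop-2-enoate | C=C(C(=O)OC)c1ccc2OC(C)(C)C=Cc2c1OC | intermediate
9 | 2-bromo-5-methoxyphenol | COc1ccc(Br)c(O)c1 | starting material
10 | methyl 3-(2-bromo-5-methoxyphenoxy)-2-(5-methoxy-2,2-dimethyl-2H-chromen-6-yl)propanoate (racemic; S drawn) | COC(=O)[C@H](COc1cc(OC)ccc1Br)c1ccc2OC(C)(C)C=Cc2c1OC | intermediate
11 | methyl 3-(2-lithio-5-methoxyphenoxy)-2-(5-methoxy-2,2-dimethyl-2H-chromen-6-yl)propanoate (racemic; one enantiomer drawn) | COC(=O)[C@H](COc1cc(OC)ccc1[Li])c1ccc2OC(C)(C)C=Cc2c1OC | intermediate (not isolated)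
12 | lithium 4,7-dimethoxy-3-(5-methoxy-2,2-dimethyl-2H-chromen-6-yl)chroman-4-olate (racemic at C3; both epimers at C4) | COc1ccc2C(OC)(O[Li])[C@@H](c3ccc4OC(C)(C)C=Cc4c3OC)COc2c1 | intermediate (not isolated)
13 | 7-methoxy-3-(5-methoxy-2,2-dimethyl-2H-chromen-6-yl)chroman-4-one (racemic; S drawn) | COc1ccc2C(=O)[C@@H](c3ccc4OC(C)(C)C=Cc4c3OC)COc2c1 | intermediate
14 | 7-methoxy-3-(5-methoxy-2,2-dimethyl-2H-chromen-6-yl)-4H-chromen-4-one | COc1ccc2c(=O)c(-c3ccc4c(c3OC)C=CC(C)(C)O4)coc2c1 | target

## Step count and risk

Total: 7 steps. Longest linear sequence: 7 steps (1 to 14). Phenol 9 is bought and enters at step 5.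

**Step 6 (key step).** The most likely failure is proton transfer in place of ring closure. The C3 hydrogen may be removed by t-BuLi or by 11, after which the aryloxide is expelled. Alternatively, 12 may collapse early, so that the ketone and methoxide meet residual base. Both follow from the acidity of the α-hydrogen of an aryl-substituted ester that has a leaving group in the β-position. The fallback changes the acyl donor. From 10, aminolysis with Me(MeO)NH·HCl and AlMe3 (CH2Cl2, 0 °C to rt) would give 3-(2-bromo-5-methoxyphenoxy)-N-methoxy-2-(5-methoxy-2,2-dimethyl-2H-chromen-6-yl)-N-methylpropanamide F1. Its α-hydrogen is less acidic, and bromine–lithium exchange (t-BuLi, THF, −100 °C) would close ring C through a lithium-chelated adduct that cannot release the ketone before work-up. The sequence rejoins the route at 13.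

**Step 5.** The most likely failure is incomplete addition, or reversal of the addition during concentration. The ortho-bromophenoxide is hindered and is a fairly good leaving group, and the adduct keeps an acidic α-hydrogen. Base-initiated oligomerisation of 8 is the second risk. The fallback makes the C–O bond by irreversible substitution. From 8, conjugate borylation (B2pin2, CuCl, Xantphos, NaOt-Bu, MeOH, THF) would give methyl 2-(5-methoxy-2,2-dimethyl-2H-chromen-6-yl)-3-(4,4,5,5-tetramethyl-1,3,2-dioxaborolan-2-yl)propanoate F2. Oxidation with NaBO3·4H2O would give methyl 3-hydroxy-2-(5-methoxy-2,2-dimethyl-2H-chromen-6-yl)propanoate F3. Mitsunobu etherification with 9 (PPh3, DIAD, toluene, 0 °C) then returns to 10.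

**Step 3.** The most likely failure is loss of the triflate group during isolation. Ionisation or hydrolysis of an electron-rich α-aryl vinyl triflate regenerates the ketone, and this would also starve step 4. The fallback avoids the triflate and the carbonylation. From 5, condensation with 2,4,6-triisopropylbenzenesulfonyl hydrazide (MeOH, cat. AcOH) would give N'-[1-(5-methoxy-2,2-dimethyl-2H-chromen-6-yl)ethylidene]-2,4,6-tri(propan-2-yl)benzenesulfonohydrazide F4. A Shapiro reaction (n-BuLi, THF/TMEDA, −78 to 0 °C) followed by a CO2 quench would give 2-(5-methoxy-2,2-dimethyl-2H-chromen-6-yl)prop-2-enoic acid F5. Methylation (MeI, K2CO3, DMF) rejoins the route at 8.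

**Step 7.** The most likely failure is oxidative degradation of the electron-rich rings B and D by the quinone. The other risk is a sluggish reaction, because enolisation and hydride abstraction next to the ortho-methoxyaryl group at C3 are hindered. The fallback replaces hydride abstraction by a palladium enolate. From 13, soft enolisation (TMSOTf, Et3N, CH2Cl2, 0 °C) would give [7-methoxy-3-(5-methoxy-2,2-dimethyl-2H-chromen-6-yl)-2H-chromen-4-yl]oxy-trimethylsilane F6. Saegusa–Ito oxidation with Pd(OAc)2 (MeCN, rt to 40 °C) would then give 14.

## Further compounds

F1 | step 6 | 3-(2-bromo-5-methoxyphenoxy)-N-methoxy-2-(5-methoxy-2,2-dimethyl-2H-chromen-6-yl)-N-methylpropanamide (racemic; one enantiomer drawn) | CON(C)C(=O)[C@H](COc1cc(OC)ccc1Br)c1ccc2OC(C)(C)C=Cc2c1OC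
F2 | step 5 | methyl 2-(5-methoxy-2,2-dimethyl-2H-chromen-6-yl)-3-(4,4,5,5-tetramethyl-1,3,2-dioxaborolan-2-yl)propanoate (racemic; one enantiomer drawn) | COC(=O)[C@H](CB1OC(C)(C)C(C)(C)O1)c1ccc2OC(C)(C)C=Cc2c1OC
F3 | step 5 | methyl 3-hydroxy-2-(5-methoxy-2,2-dimethyl-2H-chromen-6-yl)propanoate (racemic; one enantiomer drawn) | COC(=O)[C@H](CO)c1ccc2OC(C)(C)C=Cc2c1OC
F4 | step 3 | N'-[1-(5-methoxy-2,2-dimethyl-2H-chromen-6-yl)ethylidene]-2,4,6-tri(propan-2-yl)benzenesulfonohydrazide (E) | C/C(=N\NS(=O)(=O)c1c(C(C)C)cc(C(C)C)cc1C(C)C)c1ccc2OC(C)(C)C=Cc2c1OC
F5 | step 3 | 2-(5-methoxy-2,2-dimethyl-2H-chromen-6-yl)prop-2-enoic acid | C=C(C(=O)O)c1ccc2OC(C)(C)C=Cc2c1OC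
F6 | step 7 | [7-methoxy-3-(5-methoxy-2,2-dimethyl-2H-chromen-6-yl)-2H-chromen-4-yl]oxy-trimethylsilane | COc1ccc2C(O[Si](C)(C)C)=C(c3ccc4OC(C)(C)C=Cc4c3OC)COc2c1
A1 | alternative 1 | cyclohexane-1,3-dione | O=C1CCCC(=O)C1
A2 | alternative 1 | 2,2-dimethyl-7,8-dihydro-2H-chromen-5(6H)-one | CC1(C)C=CC2=C(CCCC2=O)O1
A3 | alternative 2 | (E)-1-diazo-4-(7-methoxy-4-oxo-4H-chromen-3-yl)but-3-en-2-one | COc1ccc2c(=O)c(/C=C/C(=O)C=[N+]=[N-])coc2c1
A4 | alternative 2 | triisopropyl[(5-methylhex-4-en-1-yn-1-yl)oxy]silane | CC(C)=CCC#CO[Si](C(C)C)(C(C)C)C(C)C
A5 | alternative 2 | 3-[2-hydroxy-3-(3-methylbut-2-enyl)-4-(triisopropylsilyloxy)phenyl]-7-methoxy-4H-chromen-4-one | COc1ccc2c(=O)c(-c3ccc(O[Si](C(C)C)(C(C)C)C(C)C)c(CC=C(C)C)c3O)coc2c1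
A6 | alternative 3 | 3-methoxyphenol | COc1cccc(O)c1
A7 | alternative 3 | bis(2,4,6-trichlorophenyl) 2-(5-methoxy-2,2-dimethyl-2H-chromen-6-yl)propanedioate | COc1c(C(C(=O)Oc2c(Cl)cc(Cl)cc2Cl)C(=O)Oc2c(Cl)cc(Cl)cc2Cl)ccc2OC(C)(C)C=Cc12
A8 | alternative 3 | 4-hydroxy-7-methoxy-3-(5-methoxy-2,2-dimethyl-2H-chromen-6-yl)-2H-chromen-2-one | COc1ccc2c(O)c(-c3ccc4OC(C)(C)C=Cc4c3OC)c(=O)oc2c1
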